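All constants are those of an exercise; the result is computed.

Take substrate at 0.10 M, 0.30 M and 1.0 M under the same held gas, and reckon how much target stays dissolved when the run ends.

all flasks: gas 7.1 mM (held); time 1.0 min

| run | substrate |
|---|---|
| gamma | 0.10 M |
| theta | 0.30 M |
| beta | 1.0 M |

    substrate ⇌ tight pair (K1 = 0.0027, k1 = 0.0078 /s)
    tight pair ⇌ loose pair (K2 = 1.8, k2 = 5.4 /s)
    coupling partner + tight pair → target (k3 = 78000 /M/s)
    coupling partner + loose pair → isomer of the product (k4 = 28000 /M/s)
    crystals ⇌ target, rate k5*(cs5 - [target]) while solid is left; crystals form when [target] > cs5 (cs5 = 22 mM, k5 = 1.4 /s)
    gas ⇌ coupling partner, rate k6*(csat - [coupling partner]) (k6 = 0.78 /s, csat = 7.1 mM)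

- for target the crystals are counted in
- as a solid, counted per litre of solution: crystals
- at the start none of coupling partner is dissolved
- the concentration of target that is asked is that of its free form alone
- "hardly changes" means that all values lie within two and a half points (for a concentration: within two and a half percent of the largest)
- run time (gamma): 1.0 min

- [target] (only what is free in solution) at the end for gamma, theta, beta, in this order
- the course of these numbers from the first flask to the last (rises, then falls / hardly changes / falls all the way / rises all the way / falls, then rises)

Begin with the fate of the tight pair at full [coupling partner]. Capture runs at 554 /s, return to substrate at 2.89 /s and the slip to the loose pair at 5.4 /s. So nearly all of it becomes target, and at that [coupling partner] the opening of substrate is the rate-limiting step.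

Next, look at the crystals. Gamma has the smallest charge, yet it opens 37.4 mM by the end, more than the solubility, so crystals stand there at the end.

Define the crystal lag, the time constant with which crystals, once they stand in the flask, take up an excess of dissolved target: 0.714 s. It is far shorter than the run, so take the excess over solubility as the rate of making times the lag.

Set out the rate of making at the end, and the excess it gives:

- gamma: 0.488 mM/s, excess 0.349 mM
- theta: 1.47 mM/s, excess 1.05 mM
- beta: 4.88 mM/s, excess 3.49 mM

Read down the lines. The gas can deliver at most 5.54 mM/s, and gamma's rate lies far under that, so add its excess to the solubility and get 0.0223 M.

Theta also stays under the ceiling, which gives 0.0230 M.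

Beta is the weak line. Its forward opening starts at 7.80 mM/s, above the ceiling, so the capture reckoned above at full [coupling partner] is not safe in beta. Its reckoned end rate is under the ceiling, so I commit to 0.0255 M with less confidence.

The course is then rises all the way.

The forecast gives 0.02235 M, 0.02303 M and 0.0253 M, course rises all the way, holding of the solubility limit that “free target sits just above it”. Its beta value is lower than mine.

The simulation gives 0.0223 M, 0.0230 M and 0.0253 M, course rises all the way. In beta at 1.00 min, [coupling partner] of 6.23 × 10⁻⁴ M and tight pair at 0.00944% of the charge make target at 4.58 mM/s, less than the gas ceiling. Times the crystal lag, that rate stands for 3.27 mM above the solubility of 22 mM, and the [target] stored for beta is 0.0253 M.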